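The easy mistake with flasks read at one time is to reckon a share without asking how much substrate each flask has turned.

| setting | winter | dawn | grey | ochre | teal | amber |
|---|---|---|---|---|---|---|
| substrate | 0.025 M | 0.10 M | 0.050 M | 0.050 M | 0.050 M | 0.050 M |
| gas | 11 mM (held) | 11 mM (held) | 11 mM (held) | 11 mM (held) | 11 mM (held) | 11 mM (held) |
| temperature | 26 °C | 51 °C | 60 °C | 45 °C | 15 °C | 30 °C |
| remark | run made earlier | run made earlier |  |  |  |  |
| time |  |  | 2.5 d | 2.5 d | 2.5 d | 2.5 d |

- winter (time / d: mono adduct / %, double product / %, substrate / %): 0.833: 5, 0, 98; 2.50: 10, 2, 87; 5.00: 17, 9, 78; 6.00: 17, 10, 74; 12.0: 21, 27, 52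
- dawn (time / d: mono adduct / %, double product / %, substrate / %): 0.250: 5, 3, 93; 0.500: 13, 2, 80; 1.04: 20, 9, 65; 1.67: 26, 23, 52; 3.00: 24, 46, 30

(standard deviation of a reading: 1.5 percentage points)

- the best flask by share of mono adduct in all that became mono adduct or double product; "all alike" if 1.5 percentage points covers them all (grey / ochre / teal / amber / all alike)
- share of mono adduct in all that became mono adduct or double product, grey
- share of mono adduct in all that became mono adduct or double product, ochre
- share of mono adduct in all that became mono adduct or double product, teal
- share of mono adduct in all that became mono adduct or double product, amber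

- at the start none of partner is dissolved
- reactions considered so far: substrate + partner -> mono adduct; gas <-> partner; partner + mono adduct <-> double product; partner -> decomposed reagent

I work on amber, whose temperature lies between those of the earlier runs, and I assume that percentages do not depend on the charge. At its last reading the winter flask shows 1.17 for what I call the toll: the share of double product in mono adduct plus double product, divided by the conversion of substrate. So I reckon the share as one minus toll times conversion. The dawn flask, read at 1.67 d at the same conversion of 48.0%, gives a toll of 0.978, which is lower; both carry the scatter of readings.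

Next comes conversion. I treat substrate as pseudo-first-order, with partner fed from the held gas, and read 0.0545 d⁻¹ in winter and 0.401 d⁻¹ in dawn. Interpolated, amber's rate constant is 1.38 times winter's, and this factor is smaller than the ratio of winter's two reading times 5.00 d and 2.50 d. So I place amber's conversion between winter's 13.0% and 22.0%.

On these assumptions, the lower conversion with the dawn toll gives my bound from above, 87.3%. The higher conversion with the winter toll gives my bound from below, 74.2%. Tightening, the interpolated conversion is 17.1%, and with the toll of the nearer run I commit to 80.0%.

The forecast names teal and gives amber 87% (79% to 93%), at the top edge of my bracket and above my figure. It gives grey 22%, ochre 55% and teal 92%, holding that “conversion dominates the share at a fixed 2.5 d”.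

The flasks give teal as best, at 94.9%, and grey stands at 22.0%.

    substrate + partner → mono adduct (k = 6.97 M⁻¹ h⁻¹, Ea = 86.0 kJ mol⁻¹)
    gas ⇌ partner, rate k2*(csat - [partner]) (kL = 0.412 h⁻¹)
    partner + mono adduct ⇌ double product (K = 1270 M⁻¹, k = 12.9 M⁻¹ h⁻¹, Ea = 77.0 kJ mol⁻¹, ΔH = −90.0 kJ mol⁻¹)
    partner → decomposed reagent (k = 0.210 h⁻¹, Ea = 111 kJ mol⁻¹)
    (constants at 60 °C)

Amber gives 78.2%, inside the bracket and 1.8 percentage points under my figure. Amber's substrate stood at 82% of the charge. The winter toll on amber's conversion of 17.7% gives 79.3%. On ochre, with conversion 55.1%, the two tolls give 35.5% and 46.1%, and ochre stands between them at 43.1%.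

Readings and results were computed on assumed constants; the scatter is artificial.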